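Assumption: positions use germacrane numbering (C1–C10 ring, C11–C13 lactone/exomethylene, C14 = CH3 on C10, C15 = CH2OH on C4). The SMILES is read as 4Z,6S,7R,8R,10R, that is H-6 and H-7 cis (cis-fused lactone), 8β-O-tiglate ((E)-2-methylbut-2-enoate) and 10β-CH3.

## Retrosynthetic overview
1. The furanone comes last. A macrocyclic γ-hydroxy-ynone lactone is hydrated transannularly, the 10-OH closes on C3=O (3,10-hemiketal), and water is lost.
2. Carbocycle and lactone form in one flask from an acyclic farnesane-type chain. The C6–C7 closure is the farnesyl C1→C10 bond with the same polarity, run as a 2-(alkoxycarbonyl)allylboration of a C6 aldehyde. The C6 borate then acylates on C12.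
3. The (Z)-4-oxo-enal (C3=O, C6HO, 4Z) comes from singlet-oxygen opening of a 2-alkynyl-3-(silyloxymethyl)furan.
4. The chain is built by HWE (C7=C11), Sonogashira (C2–C3), chelate-controlled ethynylation (C1–C10, sets C10) and a proline aldol of acetone with ethyl glyoxylate (C8–C9, sets C8).
5. Ring order: 10-membered carbocycle → γ-lactone → 3(2H)-furanone.

## Route

Step 1
Reactants: 1 acetone; 2 ethyl glyoxylate
Product: 3 ethyl (2R)-2-hydroxy-4-oxopentanoate
Conditions: L-proline (20 mol%), acetone (solvent), 0 °C to rt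
Reagents that add atoms: none
Why: Proline-catalysed direct aldol (List–Barbas type), in which the acetone enamine attacks the Re face of the glyoxylate aldehyde in the hydrogen-bonded chair, and this sets C8 as R.

Step 2
Reactants: 3 ethyl (2R)-2-hydroxy-4-oxopentanoate; 4 ethynylmagnesium bromide
Product: 6 (3R,5R)-5-ethynyl-3-hydroxy-5-methyloxolan-2-one, via dihydroxy ester 5 (not isolated)
Conditions: HC≡CMgBr (3 equiv), THF–CH2Cl2, −78 to −20 °C; 1 M HCl work-up
Reagents that add atoms: none
Why: Chelation-controlled Grignard addition (Cram chelate, 1,3-induction) followed by lactonisation, in which the first equivalent of 4 makes the C8 magnesium alkoxide, magnesium ties it to the ketone oxygen in a six-membered chelate, ethynyl attacks axially on the face away from C7 so that C10 is set as R (8,10-anti; about 4:1 expected, minor epimer removed at the lactone stage), and the tertiary alkoxide closes on the ester.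

Step 3
Reactants: 7 furan-3-ylmethanol
Product: 9 (2-iodofuran-3-yl)methanol, via dilithio species 8 (not isolated)
Conditions: n-BuLi (2.2 equiv), THF, −78 to 0 °C; ICH2CH2I, −78 °C
Reagents that add atoms: 1,2-diiodoethane, ICCI
Why: Alkoxide-directed ortho-lithiation of the furan at C2 followed by iodinolysis.

Step 4
Reactants: 9 (2-iodofuran-3-yl)methanol
Product: 10 tert-butyl[(2-iodofuran-3-yl)methoxy]diphenylsilane
Conditions: TBDPSCl, imidazole, CH2Cl2, rt
Reagents that add atoms: tert-butyl(chloro)diphenylsilane, CC(C)(C)[Si](Cl)(c1ccccc1)c1ccccc1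
Why: Standard silylation, which blocks the C15 hydroxyl so that it can neither be acylated in step 9 nor add 6-endo to the later ynone.

Step 5
Reactants: 6 (3R,5R)-5-ethynyl-3-hydroxy-5-methyloxolan-2-one; 10 tert-butyl[(2-iodofuran-3-yl)methoxy]diphenylsilane
Product: 11 (3R,5R)-5-{[3-(tert-butyldiphenylsilyloxymethyl)furan-2-yl]ethynyl}-3-hydroxy-5-methyloxolan-2-one
Conditions: PdCl2(PPh3)2 (2 mol%), CuI (4 mol%), Et3N, THF, rt
Reagents that add atoms: none
Why: Sonogashira coupling of a reactive 2-iodofuran at room temperature forms C2–C3 and leaves the lactone and both stereocentres untouched.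

Step 6
Reactants: 11 the coupled lactone
Product: 12 (3R,5R)-5-{[3-(tert-butyldiphenylsilyloxymethyl)furan-2-yl]ethynyl}-5-methyloxolane-2,3-diol (lactol; anomer mixture)
Conditions: i-Bu2AlH (2.5 equiv), CH2Cl2, −78 °C; aq. potassium sodium tartrate
Reagents that add atoms: none
Why: Partial reduction of a lactone to the lactol, in which the α-alkoxide-chelated aluminium hemiacetal stops over-reduction and C7 reaches the aldehyde level.

Step 7
Reactants: 13 triethyl phosphonoacetate; 14 2-(bromomethyl)-4,4,5,5-tetramethyl-1,3,2-dioxaborolane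
Product: 16 ethyl 2-(diethoxyphosphoryl)-3-(pinacolboryl)propanoate (racemic), via sodium phosphonoacetate 15 (not isolated)
Conditions: NaH, THF, 0 °C; then 14, rt to 50 °C
Reagents that add atoms: none
Why: C-alkylation of a stabilised phosphonate anion by an α-halomethylboronate (SN2, or boron ate complex then 1,2-shift, Matteson type).

Step 8
Reactants: 12 the lactol; 16 the boryl phosphonate
Product: 18 ethyl (2E,4R,6R)-8-[3-(tert-butyldiphenylsilyloxymethyl)furan-2-yl]-4,6-dihydroxy-6-methyl-2-[(pinacolboryl)methyl]oct-2-en-7-ynoate, via sodium phosphonate anion 17 (not isolated)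
Conditions: 16 (2.5 equiv), NaH (2.4 equiv), THF, 0 °C; then 12, 0 °C to rt
Reagents that add atoms: none
Why: Horner–Wadsworth–Emmons olefination of the open hydroxy-aldehyde form of the lactol, in which the α-branched phosphonate gives mainly the enoate with C8 trans to CO2Et (cis to CH2B), no stereocentre is touched, and the minor geometric isomer lactonises to a butenolide that is removed by chromatography.

Step 9
Reactants: 18 the allylboronate diol; 19 tiglic acid
Product: 20 ethyl (2E,4R,6R)-8-[3-(tert-butyldiphenylsilyloxymethyl)furan-2-yl]-6-hydroxy-6-methyl-4-[(E)-2-methylbut-2-enoyloxy]-2-[(pinacolboryl)methyl]oct-2-en-7-ynoate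
Conditions: DCC, DMAP (cat.), CH2Cl2, 0 °C to rt
Reagents that add atoms: none
Why: Steglich esterification acylates only the secondary C8 hydroxyl (the tertiary propargylic 10-OH is inert) with retention at C8, and tiglate is the stable geometric isomer.

Step 10
Reactants: 20 the tiglate allylboronate
Product: 22 ethyl (2E,4R,6R,10Z)-10-(tert-butyldiphenylsilyloxymethyl)-6-hydroxy-6-methyl-4-[(E)-2-methylbut-2-enoyloxy]-9,12-dioxo-2-[(pinacolboryl)methyl]dodeca-2,10-dien-7-ynoate, via endoperoxide 21 (not isolated)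
Conditions: O2, hν (visible), tetraphenylporphyrin (1 mol%), CH2Cl2, −78 °C; Me2S (2 equiv), −78 to 0 °C; quick filtration through deactivated silica, used at once
Reagents that add atoms: oxygen, O=O
Why: [4+2] cycloaddition of singlet oxygen to the furan (far faster than the ene reaction of the electron-poor enoates) and reductive opening of 21 by Me2S, which unmasks C3=O and C6HO on the same side of C4=C5 and so fixes 4Z.

Step 11
Reactants: 22 the acyclic (Z)-keto-enal allylboronate
Product: 24 (4Z,6S,7R,8R,10R)-15-(tert-butyldiphenylsilyloxy)-10-hydroxy-3-oxo-8-tigloyloxygermacra-4,11(13)-dien-1-yn-12,6-olide, via macrocyclic borate 23 (not isolated)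
Conditions: Sc(OTf)3 (1 equiv), 4 Å MS, CH2Cl2, 22 added over 12 h (final 1 mM), 0 °C to rt
Reagents that add atoms: none
Why: Proposed new method: a 10-membered-ring version of the Lewis-acid-catalysed 2-(alkoxycarbonyl)allylboration/lactonisation of aldehydes, in which Sc(OTf)3 binds a boronate oxygen and speeds the closed Zimmerman–Traxler chair, only the very electrophilic C6 aldehyde can bind boron (attack at C3=O would need a cycloheptyne, and the boronate is too poor a π-nucleophile for open conjugate addition at C1), C8 cis to CH2B sits axial so C6/C7 come out syn (cis-lactone, 6S), the A(1,3)-minimised rotamer at C8 (H-8 eclipsing C13) places the new bond anti to C9 and gives 7R, and the C6 borate then acylates on the ethyl ester; the closest known reactions are intermolecular Sc(OTf)3-catalysed additions of 3-substituted 2-(alkoxycarbonyl)allylboronates, intramolecular allylborations to small rings and Barbier macrocyclisations to germacranolides.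

Step 12
Reactants: 24 the macrocyclic ynone lactone
Product: 27 target (4Z,6S,7R,8R,10R)-3,10-epoxy-15-hydroxy-1-oxo-8-tigloyloxygermacra-2,4,11(13)-trien-12,6-olide, via diketone 25 (not isolated), via silyl ether 26 (not isolated)
Conditions: (4-CF3C6H4)3PAuCl (5 mol%), AgOTf (5 mol%), wet toluene, rt; then HF·pyridine, THF, 0 °C to rt
Reagents that add atoms: water, O
Why: Gold-catalysed isomerisation of a γ-hydroxy alkynone to a 3(2H)-furanone run transannularly, in which water adds at C1 of the bent, gold-activated ynone to give 25, the 10-OH closes on C3 (3,10-hemiketal) and loss of water gives 26 with C10 untouched, and fluoride then frees the C15 hydroxyl.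

## Compound list
1 | acetone | CC(C)=O | starting material
2 | ethyl glyoxylate | CCOC(=O)C=O | starting material
3 | ethyl (2R)-2-hydroxy-4-oxopentanoate | CCOC(=O)[C@H](O)CC(C)=O | intermediate
4 | ethynylmagnesium bromide | C#C[Mg]Br | starting material
5 | ethyl (2R,4R)-2,4-dihydroxy-4-methylhex-5-ynoate (present as its bromomagnesium alkoxide) | CCOC(=O)[C@H](O)C[C@@](C)(O)C#C | intermediate
6 | (3R,5R)-5-ethynyl-3-hydroxy-5-methyloxolan-2-one | O=C1O[C@@](C)(C#C)C[C@H]1O | intermediate
7 | furan-3-ylmethanol | OCc1ccoc1 | starting material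
8 | lithium (2-lithiofuran-3-yl)methoxide | [Li]OCc1ccoc1[Li] | intermediate
9 | (2-iodofuran-3-yl)methanol | OCc1ccoc1I | intermediate
10 | tert-butyl[(2-iodofuran-3-yl)methoxy]diphenylsilane | CC(C)(C)[Si](OCc1ccoc1I)(c1ccccc1)c1ccccc1 | intermediate
11 | (3R,5R)-5-{[3-(TBDPS-oxymethyl)furan-2-yl]ethynyl}-3-hydroxy-5-methyloxolan-2-one | O=C1O[C@@](C)(C#Cc2occc2CO[Si](c2ccccc2)(c2ccccc2)C(C)(C)C)C[C@H]1O | intermediate
12 | lactol of 11, (3R,5R), anomer mixture | OC1O[C@@](C)(C#Cc2occc2CO[Si](c2ccccc2)(c2ccccc2)C(C)(C)C)C[C@H]1O | intermediate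
13 | triethyl phosphonoacetate | CCOC(=O)CP(=O)(OCC)OCC | starting material
14 | 2-(bromomethyl)-4,4,5,5-tetramethyl-1,3,2-dioxaborolane | BrCB1OC(C)(C)C(C)(C)O1 | starting material
15 | sodium salt of 13 | [Na+].CCOC(=O)[CH-]P(=O)(OCC)OCC | intermediate
16 | ethyl 2-(diethoxyphosphoryl)-3-(pinacolboryl)propanoate (racemic) | CCOC(=O)C(CB1OC(C)(C)C(C)(C)O1)P(=O)(OCC)OCC | intermediate
17 | sodium salt of 16 | [Na+].CCOC(=O)[C-](CB1OC(C)(C)C(C)(C)O1)P(=O)(OCC)OCC | intermediate
18 | (2E,4R,6R)-allylboronate diol (C8 cis to CH2B) | CCOC(=O)/C(CB1OC(C)(C)C(C)(C)O1)=C/[C@H](O)C[C@@](C)(O)C#Cc1occc1CO[Si](c1ccccc1)(c1ccccc1)C(C)(C)C | intermediate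
19 | tiglic acid | C/C=C(\C)C(=O)O | starting material
20 | 8-O-tiglate of 18 | CCOC(=O)/C(CB1OC(C)(C)C(C)(C)O1)=C/[C@H](OC(=O)/C(C)=C/C)C[C@@](C)(O)C#Cc1occc1CO[Si](c1ccccc1)(c1ccccc1)C(C)(C)C | intermediate
21 | furan endoperoxide of 20 (2,3,7-trioxabicyclo[2.2.1]hept-5-ene, both faces) | CCOC(=O)/C(CB1OC(C)(C)C(C)(C)O1)=C/[C@H](OC(=O)/C(C)=C/C)C[C@@](C)(O)C#CC12OOC(O1)C=C2CO[Si](c1ccccc1)(c1ccccc1)C(C)(C)C | intermediate
22 | acyclic (4Z)-3-oxo-6-al ynone allylboronate | CCOC(=O)/C(CB1OC(C)(C)C(C)(C)O1)=C/[C@H](OC(=O)/C(C)=C/C)C[C@@](C)(O)C#CC(=O)/C(CO[Si](c1ccccc1)(c1ccccc1)C(C)(C)C)=C\C=O | intermediate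
23 | macrocyclic ethyl acrylate with 6β-O-Bpin, 7α-H, 8β-O-tiglate, 10α-OH, 4Z, 1-yne, 3-one | CCOC(=O)C(=C)[C@H]1[C@@H](OB2OC(C)(C)C(C)(C)O2)/C=C(/CO[Si](c2ccccc2)(c2ccccc2)C(C)(C)C)C(=O)C#C[C@](C)(O)C[C@H]1OC(=O)/C(C)=C/C | intermediate
24 | (4Z,6S,7R,8R,10R) macrocyclic γ-hydroxy-ynone, cis-fused α-methylene lactone | C=C1C(=O)O[C@H]2/C=C(/CO[Si](c3ccccc3)(c3ccccc3)C(C)(C)C)C(=O)C#C[C@](C)(O)C[C@@H](OC(=O)/C(C)=C/C)[C@@H]12 | intermediate
25 | (4Z,6S,7R,8R,10R) 10-hydroxy-1,3-dione | C=C1C(=O)O[C@H]2/C=C(/CO[Si](c3ccccc3)(c3ccccc3)C(C)(C)C)C(=O)CC(=O)[C@](C)(O)C[C@@H](OC(=O)/C(C)=C/C)[C@@H]12 | intermediate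
26 | 15-O-TBDPS ether of 27 | C=C1C(=O)O[C@H]2/C=C(/CO[Si](c3ccccc3)(c3ccccc3)C(C)(C)C)C3=CC(=O)[C@@](C)(C[C@@H](OC(=O)/C(C)=C/C)[C@@H]12)O3 | intermediate
27 | CNP0269689.6 | C=C1C(=O)O[C@H]2/C=C(/CO)C3=CC(=O)[C@@](C)(C[C@@H](OC(=O)/C(C)=C/C)[C@@H]12)O3 | target

## Count and risks
Total steps: 12.
Longest linear sequence: 9 (steps 1, 2, 5, 6, 8, 9, 10, 11, 12). The furan branch (steps 3, 4, 5, 6, 8, 9, 10, 11, 12) is equally long.

**Step 11 (macrocyclic allylboration).** The ring closure may be too slow, or may give the wrong C6/C7 pair.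
- The fallback sets out from 22 and comes back at 26, and it reverses the last two ring closures.
- 22 is first treated with the gold catalyst in wet toluene to give the acyclic 3(2H)-furanone enal F1. Its rigid, bent furanone holds C6 near C7 and no longer carries an ynone.
- The C6–C7 closure and lactonisation (Sc(OTf)3, or heating in toluene, high dilution) then give 26 directly. HF·pyridine completes the route.

**Step 8 (HWE with the untested boryl phosphonate on a lactol).**
- The fallback sets out from 12 and comes back at 18.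
- Wittig olefination of 12 with ethyl bromo(triphenylphosphoranylidene)acetate gives the (Z)-α-bromo enoate diol F2, in which C8 is cis to Br.
- Negishi coupling with (pinacolboryl)methylzinc iodide (from ICH2Bpin and zinc dust) and Pd(PPh3)4 in THF replaces Br by CH2Bpin with retention of geometry.

**Step 10 (isolation of the labile Z-keto-enal, with Z to E drift).**
- The fallback sets out from 20 and comes back at 24.
- The furan is oxidised with NBS in methanol (NaHCO3, −40 °C) to the stable, chromatographable 2,5-dimethoxy-2,5-dihydrofuran F3, a ring-locked masked ene-dione.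
- F3 is unmasked only under the cyclisation conditions (Sc(OTf)3, CH2Cl2 with 3 equiv of water, high dilution). Compound 22 is then present only fleetingly and goes straight on to 24.

## Further compounds
F1 | step 11 | acyclic furanone enal, (8R,10R), 4Z, allylboronate retained | CCOC(=O)/C(CB1OC(C)(C)C(C)(C)O1)=C/[C@H](OC(=O)/C(C)=C/C)C[C@@]1(C)OC(=CC1=O)/C(CO[Si](c1ccccc1)(c1ccccc1)C(C)(C)C)=C\C=O
F2 | step 8 | ethyl (2Z,4R,6R)-2-bromo-8-[3-(TBDPS-oxymethyl)furan-2-yl]-4,6-dihydroxy-6-methyloct-2-en-7-ynoate | CCOC(=O)/C(Br)=C/[C@H](O)C[C@@](C)(O)C#Cc1occc1CO[Si](c1ccccc1)(c1ccccc1)C(C)(C)C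
F3 | step 10 | 2,5-dimethoxy-2,5-dihydrofuran from 20 (acetal epimers) | CCOC(=O)/C(CB1OC(C)(C)C(C)(C)O1)=C/[C@H](OC(=O)/C(C)=C/C)C[C@@](C)(O)C#CC1(OC)OC(OC)C=C1CO[Si](c1ccccc1)(c1ccccc1)C(C)(C)C
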